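**Retrosynthetic overview**
1. Theasinensin B ⇐ debenzylation and desilylation ⇐ mono-galloylation of a protected, twofold-symmetric bis(epigallocatechin), whose two 3-OH groups are homotopic.
2. Both (2R,3R) pairs ⇐ bis(flavan-3-one) by asymmetric transfer hydrogenation under dynamic kinetic resolution ⇐ Nef reaction ⇐ bis(3-nitroflavan).
3. Key disconnection: the C2–C3 bond of both rings C in one operation, from a bis(aryl benzyl ether) carrying an (E)-nitrovinyl group ortho to each ether oxygen (1,5-hydride shift from C2–H to C4, then nitronate C3 to oxocarbenium C2 closure).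
4. Enabling feature: in each unit C2 is a CH between O1 and the electron-rich ring B (a hydridic benzylic ether C–H) and lies 1,5 to C4 through O1–C8a–C4a of ring A; C4 is a CH2 in the target (hydride acceptor) and C3 bears the oxygen (nitro as masked carbonyl); the two units are equivalent about the biaryl axis.
5. Ring order: ring A (phloroglucinaldehyde) and rings B/B′ with the R axis (ellagic acid, whose two lactone carbonyl carbons become both C2 atoms) come from the starting materials; both rings C form in step 8.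

Key step: step 8

Remark: the SMILES carries no descriptor for the biaryl axis; the R axis of natural theasinensin B is assumed, set in step 2 and given in the names, and it cannot appear in the SMILES strings below.

**Route**

Step 1
Reactants: 1 ellagic acid
Product: 2 tetra-O-benzylellagic acid
Conditions: BnBr (4.4 equiv), K2CO3, DMF, 80 °C
Reagents that add atoms: benzyl bromide, BrCc1ccccc1
Why: Williamson O-benzylation of the four phenols; under anhydrous carbonate the two lactones should stay closed, so the planar dilactone still holds the B–B′ biaryl bond and the two carbons that become C2 of both flavan units.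

Step 2
Reactants: 2 tetra-O-benzylellagic acid
Product: 4 (R)-tetrabenzyloxy bis(hydroxymethyl)biphenyldiol, via mono-lactone 3 (not isolated)
Conditions: 2-methyl-CBS-oxazaborolidine (3 equiv) of the handedness that delivers atropisomer 4, BH3·THF (8 equiv), THF, 0 °C to rt; MeOH quench
Reagents that add atoms: none
Why: Atroposelective reductive opening of a configurationally labile biaryl lactone: the first lactone opens without stereochemical consequence to mono-lactone 3, whose twisted forms interconvert quickly, and the chiral oxazaborolidine–borane complex should reduce one of them faster (dynamic kinetic resolution), so the axis is fixed when the second bridge opens; the sense of induction has to be established on the first run.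

Step 3
Reactants: 4 (R)-tetrabenzyloxy bis(hydroxymethyl)biphenyldiol
Product: 5 (R)-hexakis(benzyloxy)biphenyl-2,2′-dimethanol
Conditions: BnBr (2.2 equiv), K2CO3, acetone, reflux
Reagents that add atoms: benzyl bromide, BrCc1ccccc1
Why: Chemoselective Williamson benzylation, since carbonate deprotonates only the two phenols and leaves the benzylic alcohols free; the tetra-ortho-substituted axis cannot rotate under these conditions.

Step 4
Reactants: 5 (R)-hexakis(benzyloxy)biphenyl-2,2′-dimethanol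
Product: 6 (R)-hexakis(benzyloxy)-2,2′-bis(bromomethyl)biphenyl
Conditions: PBr3, CH2Cl2, 0 °C
Reagents that add atoms: phosphorus tribromide, BrP(Br)Br
Why: The electron-rich benzylic alcohols are converted into bromides through their phosphite esters (SN2 by bromide) at low temperature, which should outrun closure to the dibenzoxepine.

Step 5
Reactants: 7 2,4,6-trihydroxybenzaldehyde
Product: 8 2-hydroxy-4,6-bis(triisopropylsilyloxy)benzaldehyde
Conditions: i-Pr3SiCl (2.1 equiv), imidazole, DMF, 0 °C to rt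
Reagents that add atoms: triisopropylsilyl chloride, CC(C)[Si](Cl)(C(C)C)C(C)C
Why: Silyl ether formation at the para hydroxyl and one ortho hydroxyl, the other ortho hydroxyl being deactivated by its hydrogen bond to the formyl oxygen; silyl groups are chosen because they offer no hydridic C–H bond next to oxygen in step 8.

Step 6
Reactants: 6 (R)-hexakis(benzyloxy)-2,2′-bis(bromomethyl)biphenyl; 8 2-hydroxy-4,6-bis(triisopropylsilyloxy)benzaldehyde (2.1 equiv)
Product: 9 (R)-bis(aryl benzyl ether) dialdehyde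
Conditions: K2CO3, n-Bu4NI (cat.), acetone, 50 °C
Reagents that add atoms: none
Why: Twofold Williamson ether synthesis: the hydrogen-bonded phenol of 8 is acidic enough for carbonate and displaces both benzylic bromides (SN2), creating the O1–C2 bonds of both units.

Step 7
Reactants: 9 (R)-bis(aryl benzyl ether) dialdehyde
Product: 10 (R)-bis(aryl benzyl ether) bis[(E)-nitroalkene]
Conditions: MeNO2 (solvent), NH4OAc (cat.), 90 °C
Reagents that add atoms: nitromethane, C[N+](=O)[O-]
Why: Twofold Henry (nitroaldol) condensation; dehydration to the conjugated nitroalkene is driven by heat and the E geometry is the thermodynamic one.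

Step 8
Reactants: 10 (R)-bis(aryl benzyl ether) bis[(E)-nitroalkene]
Product: 12 (R)-bis(3-nitroflavan) (C2/C3 stereoisomer mixture), via mono-cyclised nitroalkene 11 (not isolated)
Conditions: Sc(OTf)3 (20 mol %), 4 Å MS, ClCH2CH2Cl (0.01 M), 80 °C
Reagents that add atoms: none
Why: Proposed new method: Sc(OTf)3 bound to the nitro oxygens should make C4 of each (E)-nitroalkene electrophilic enough to take a hydride suprafacially from the C2 methylene that sits 1,5 to it (O1–C8a–C4a–C4), a C–H bond both benzylic to the tris(benzyloxy)phenyl ring B and α to O1, giving an O-aryl oxocarbenium ion at C2 and a scandium nitronate at C3; the closest known reaction type is the Lewis-acid-catalysed 1,5-hydride shift/cyclization (internal redox) of ortho-(benzyloxy)aryl alkylidene malonates and barbiturates to 2-arylchromans, and the hydride-accepting ability of activated nitroalkenes is known from their transfer hydrogenation by Hantzsch esters. The nitronate carbon then attacks the oxocarbenium carbon in a 6-endo-trig closure (the C2=O1 bond lies inside the new ring, the C3=N bond outside), which forms the C2–C3 bond and ring C; the sequence runs twice, through the mono-cyclised compound 11, and is a pure isomerisation that also delivers C4 as the methylene of the target. C2 and C3 are created here, and a chair-like transition state with aryl and nitro groups pseudo-equatorial should favour the 2,3-trans relationship, but neither centre has to be controlled, because C3 becomes sp2 in step 9 and C2 is made labile and fixed in step 10; the axis is untouched. The step needs chemoselectivity for the ring B methylene as hydride donor and for hydride transfer over arene addition to the nitroalkene: the only other oxygen ortho to the acceptor carries a silyl group without an α C–H bond, the six-membered hydride-transfer geometry should beat the seven-membered Friedel–Crafts closure by C6 of ring B, and high dilution suppresses intermolecular arylation by ring A.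

Step 9
Reactants: 12 (R)-bis(3-nitroflavan)
Product: 14 (R)-bis(flavan-3-one) (C2 epimer mixture), via dipotassium bis-nitronate 13 (not isolated)
Conditions: KOtBu, THF, −20 °C; then aq. TiCl3, NH4OAc buffer (pH 5–6), 0 °C to rt
Reagents that add atoms: water, O
Why: Nef reaction in its titanium trichloride variant: tert-butoxide forms the nitronates, trivalent titanium reduces their N–O bonds and the buffered water hydrolyses the resulting C=N bonds to the ketones, conditions that should spare silyl ethers, benzyl ethers and the electron-rich rings; epimerisation at C2 is of no concern here.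

Step 10
Reactants: 14 (R)-bis(flavan-3-one)
Product: 15 (R)-(2R,3R,2′R,3′R)-bis(flavan-3-ol)
Conditions: RuCl[(R,R)-TsDPEN](p-cymene) (10 mol %), HCO2H/Et3N (2:5), DMF, 40 °C
Reagents that add atoms: none
Why: Noyori–Ikariya asymmetric transfer hydrogenation under dynamic kinetic resolution: C2 of each flavan-3-one (benzylic, α to O1 and to the carbonyl) epimerises through the enol in the formate/amine medium, the (R,R) catalyst should give the 3R carbinol (C2 side acting as the larger flank) and reduce fastest the C2 epimer attacked anti to ring B, so each unit converges on the (2R,3R)-cis flavan-3-ol while the axis is untouched.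

Step 11
Reactants: 15 (R)-(2R,3R,2′R,3′R)-bis(flavan-3-ol); 16 3,4,5-tris(benzyloxy)benzoic acid (1.0 equiv)
Product: 17 protected mono-gallate
Conditions: DCC, DMAP (cat.), CH2Cl2, 0 °C to rt
Reagents that add atoms: none
Why: Steglich esterification with one equivalent of acid: the two 3-hydroxyls are homotopic (twofold symmetry about the biaryl axis), so only one mono-ester can form; unreacted diol is recycled and the diester is separated.

Step 12
Reactants: 17 protected mono-gallate
Product: 18 nona-O-benzyl theasinensin B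
Conditions: n-Bu4NF, AcOH (1:1), THF, 0 °C
Reagents that add atoms: none
Why: Fluoride cleaves the four aryl silyl ethers (strong Si–F bond), and the acetic acid buffer keeps the liberated phenols protonated so that the gallate ester should neither migrate nor hydrolyse.

Step 13
Reactants: 18 nona-O-benzyl theasinensin B
Product: 19 theasinensin B
Conditions: H2 (1 atm), Pd(OH)2/C, THF/MeOH, rt; filtration under argon
Reagents that add atoms: none
Why: Hydrogenolysis of the nine benzyl ethers under neutral conditions should leave the gallate ester, the C2–O1 bonds of the flavans and all stereocentres intact and give the target after filtration.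

**Compound list**

1 | ellagic acid (2,3,7,8-tetrahydroxychromeno[5,4,3-cde]chromene-5,10-dione) | O=C1Oc2c(O)c(O)cc3C(=O)Oc4c(O)c(O)cc1c4-c23 | starting material

2 | 2,3,7,8-tetrakis(benzyloxy)chromeno[5,4,3-cde]chromene-5,10-dione (tetra-O-benzylellagic acid) | O=C1Oc2c(OCc5ccccc5)c(OCc5ccccc5)cc3C(=O)Oc4c(OCc5ccccc5)c(OCc5ccccc5)cc1c4-c23 | intermediate

3 | 3,4,8,9-tetrakis(benzyloxy)-10-hydroxy-1-(hydroxymethyl)-6H-benzo[c]chromen-6-one (half-opened mono-lactone, axis still mobile) | O=C1Oc2c(OCc3ccccc3)c(OCc3ccccc3)cc(CO)c2-c2c(O)c(OCc3ccccc3)c(OCc3ccccc3)cc12 | intermediate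

4 | (R)-3,3′,4,4′-tetrakis(benzyloxy)-6,6′-bis(hydroxymethyl)biphenyl-2,2′-diol | OCc1cc(OCc2ccccc2)c(OCc2ccccc2)c(O)c1-c1c(CO)cc(OCc2ccccc2)c(OCc2ccccc2)c1O | intermediate

5 | (R)-[4,4′,5,5′,6,6′-hexakis(benzyloxy)biphenyl-2,2′-diyl]dimethanol | OCc1cc(OCc2ccccc2)c(OCc2ccccc2)c(OCc2ccccc2)c1-c1c(CO)cc(OCc2ccccc2)c(OCc2ccccc2)c1OCc1ccccc1 | intermediate

6 | (R)-4,4′,5,5′,6,6′-hexakis(benzyloxy)-2,2′-bis(bromomethyl)biphenyl | BrCc1cc(OCc2ccccc2)c(OCc2ccccc2)c(OCc2ccccc2)c1-c1c(CBr)cc(OCc2ccccc2)c(OCc2ccccc2)c1OCc1ccccc1 | intermediate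

7 | 2,4,6-trihydroxybenzaldehyde | O=Cc1c(O)cc(O)cc1O | starting material

8 | 2-hydroxy-4,6-bis[(triisopropylsilyl)oxy]benzaldehyde | O=Cc1c(O)cc(O[Si](C(C)C)(C(C)C)C(C)C)cc1O[Si](C(C)C)(C(C)C)C(C)C | intermediate

9 | (R)-2,2′-{[4,4′,5,5′,6,6′-hexakis(benzyloxy)biphenyl-2,2′-diyl]bis(methyleneoxy)}bis{4,6-bis[(triisopropylsilyl)oxy]benzaldehyde} | O=Cc1c(O[Si](C(C)C)(C(C)C)C(C)C)cc(O[Si](C(C)C)(C(C)C)C(C)C)cc1OCc1cc(OCc2ccccc2)c(OCc2ccccc2)c(OCc2ccccc2)c1-c1c(COc2cc(O[Si](C(C)C)(C(C)C)C(C)C)cc(O[Si](C(C)C)(C(C)C)C(C)C)c2C=O)cc(OCc2ccccc2)c(OCc2ccccc2)c1OCc1ccccc1 | intermediate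

10 | (R)-4,4′,5,5′,6,6′-hexakis(benzyloxy)-2,2′-bis({2-[(E)-2-nitroethenyl]-3,5-bis[(triisopropylsilyl)oxy]phenoxy}methyl)biphenyl | [O-][N+](=O)/C=C/c1c(O[Si](C(C)C)(C(C)C)C(C)C)cc(O[Si](C(C)C)(C(C)C)C(C)C)cc1OCc1cc(OCc2ccccc2)c(OCc2ccccc2)c(OCc2ccccc2)c1-c1c(COc2cc(O[Si](C(C)C)(C(C)C)C(C)C)cc(O[Si](C(C)C)(C(C)C)C(C)C)c2/C=C/[N+](=O)[O-])cc(OCc2ccccc2)c(OCc2ccccc2)c1OCc1ccccc1 | intermediate

11 | mono-cyclised compound, R axis: one 3-nitro-5,7-bis(triisopropylsilyloxy)flavan unit (C2/C3 undefined) and one remaining (E)-nitrovinyl aryl benzyl ether arm | [O-][N+](=O)C1Cc2c(O[Si](C(C)C)(C(C)C)C(C)C)cc(O[Si](C(C)C)(C(C)C)C(C)C)cc2OC1c1cc(OCc2ccccc2)c(OCc2ccccc2)c(OCc2ccccc2)c1-c1c(COc2cc(O[Si](C(C)C)(C(C)C)C(C)C)cc(O[Si](C(C)C)(C(C)C)C(C)C)c2/C=C/[N+](=O)[O-])cc(OCc2ccccc2)c(OCc2ccccc2)c1OCc1ccccc1 | intermediate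

12 | (R-axis) 2,2′-[4,4′,5,5′,6,6′-hexakis(benzyloxy)biphenyl-2,2′-diyl]bis{3-nitro-5,7-bis[(triisopropylsilyl)oxy]chroman}, mixture of C2/C3 stereoisomers (2,3-trans units expected to predominate; centres left undefined in the SMILES) | [O-][N+](=O)C1Cc2c(O[Si](C(C)C)(C(C)C)C(C)C)cc(O[Si](C(C)C)(C(C)C)C(C)C)cc2OC1c1cc(OCc2ccccc2)c(OCc2ccccc2)c(OCc2ccccc2)c1-c1c(C2Oc3cc(O[Si](C(C)C)(C(C)C)C(C)C)cc(O[Si](C(C)C)(C(C)C)C(C)C)c3CC2[N+](=O)[O-])cc(OCc2ccccc2)c(OCc2ccccc2)c1OCc1ccccc1 | intermediate

13 | dipotassium bis-nitronate of 12 (C2 undefined) | [K+].[K+].[O-][N+]([O-])=C1Cc2c(O[Si](C(C)C)(C(C)C)C(C)C)cc(O[Si](C(C)C)(C(C)C)C(C)C)cc2OC1c1cc(OCc2ccccc2)c(OCc2ccccc2)c(OCc2ccccc2)c1-c1c(C2Oc3cc(O[Si](C(C)C)(C(C)C)C(C)C)cc(O[Si](C(C)C)(C(C)C)C(C)C)c3CC2=[N+]([O-])[O-])cc(OCc2ccccc2)c(OCc2ccccc2)c1OCc1ccccc1 | intermediate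

14 | (R-axis) 2,2′-[4,4′,5,5′,6,6′-hexakis(benzyloxy)biphenyl-2,2′-diyl]bis{5,7-bis[(triisopropylsilyl)oxy]chroman-3-one}, mixture of C2 epimers (left undefined in the SMILES) | O=C1Cc2c(O[Si](C(C)C)(C(C)C)C(C)C)cc(O[Si](C(C)C)(C(C)C)C(C)C)cc2OC1c1cc(OCc2ccccc2)c(OCc2ccccc2)c(OCc2ccccc2)c1-c1c(C2Oc3cc(O[Si](C(C)C)(C(C)C)C(C)C)cc(O[Si](C(C)C)(C(C)C)C(C)C)c3CC2=O)cc(OCc2ccccc2)c(OCc2ccccc2)c1OCc1ccccc1 | intermediate

15 | (R-axis) (2R,3R,2′R,3′R)-2,2′-[4,4′,5,5′,6,6′-hexakis(benzyloxy)biphenyl-2,2′-diyl]bis{5,7-bis[(triisopropylsilyl)oxy]chroman-3-ol}, both units 2,3-cis | O[C@@H]1Cc2c(O[Si](C(C)C)(C(C)C)C(C)C)cc(O[Si](C(C)C)(C(C)C)C(C)C)cc2O[C@@H]1c1cc(OCc2ccccc2)c(OCc2ccccc2)c(OCc2ccccc2)c1-c1c([C@H]2Oc3cc(O[Si](C(C)C)(C(C)C)C(C)C)cc(O[Si](C(C)C)(C(C)C)C(C)C)c3C[C@H]2O)cc(OCc2ccccc2)c(OCc2ccccc2)c1OCc1ccccc1 | intermediate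

16 | 3,4,5-tris(benzyloxy)benzoic acid | O=C(O)c1cc(OCc2ccccc2)c(OCc2ccccc2)c(OCc2ccccc2)c1 | starting material

17 | mono-3-O-[3,4,5-tris(benzyloxy)benzoate] of 15 (R axis; 2R,3R,2′R,3′R) | O=C(O[C@@H]1Cc2c(O[Si](C(C)C)(C(C)C)C(C)C)cc(O[Si](C(C)C)(C(C)C)C(C)C)cc2O[C@@H]1c1cc(OCc2ccccc2)c(OCc2ccccc2)c(OCc2ccccc2)c1-c1c([C@H]2Oc3cc(O[Si](C(C)C)(C(C)C)C(C)C)cc(O[Si](C(C)C)(C(C)C)C(C)C)c3C[C@H]2O)cc(OCc2ccccc2)c(OCc2ccccc2)c1OCc1ccccc1)c1cc(OCc2ccccc2)c(OCc2ccccc2)c(OCc2ccccc2)c1 | intermediate

18 | nona-O-benzyl theasinensin B (rings A free; R axis; 2R,3R,2′R,3′R) | O=C(O[C@@H]1Cc2c(O)cc(O)cc2O[C@@H]1c1cc(OCc2ccccc2)c(OCc2ccccc2)c(OCc2ccccc2)c1-c1c([C@H]2Oc3cc(O)cc(O)c3C[C@H]2O)cc(OCc2ccccc2)c(OCc2ccccc2)c1OCc1ccccc1)c1cc(OCc2ccccc2)c(OCc2ccccc2)c(OCc2ccccc2)c1 | intermediate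

19 | theasinensin B (R axis; 2R,3R,2′R,3′R) | O=C(O[C@@H]1Cc2c(O)cc(O)cc2O[C@@H]1c1cc(O)c(O)c(O)c1-c1c([C@H]2Oc3cc(O)cc(O)c3C[C@H]2O)cc(O)c(O)c1O)c1cc(O)c(O)c(O)c1 | target

**Step count**

Total steps: 13. Longest linear sequence: 12 (steps 1–4 and 6–13, from ellagic acid); step 5 is a one-step branch.

**Steps most likely to fail**

Step 8. The hydride transfer from the benzylic ether C–H to the nitroalkene may be too slow, so that ionisation of the electron-rich benzylic C–O bond, seven-membered Friedel–Crafts addition of ring B to the nitroalkene or intermolecular arylation by ring A take over. The fallback uses known chemistry, sets out from 5 and comes back at 12. MnO2 oxidation of 5 gives (R)-4,4′,5,5′,6,6′-hexakis(benzyloxy)biphenyl-2,2′-dicarbaldehyde F1. Henry condensation with nitromethane (NH4OAc) gives the bis[(E)-2-nitrovinyl]biaryl F2. The DABCO-mediated oxa-Michael/Henry/dehydration sequence with two equivalents of salicylaldehyde 8 gives the bis(3-nitro-2H-chromene) F3. NaBH4 then reduces both nitroalkene C=C bonds to give 12 as a stereoisomer mixture, which steps 9 and 10 accept. In this fallback each ring C is closed through O1–C2 and C3–C4 instead.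

Step 10. Epimerisation at C2 may be slower than reduction, so that the resolution is not dynamic, or the catalyst-controlled facial preference may clash with the fixed axis. The fallback sets out from 14 and comes back at 15. LiBH(s-Bu)3 at −78 °C should reduce both ketones anti to ring B and so give a 2,3-cis unit whatever the configuration at C2. Three cis,cis-diols are expected: 15, the mixed (2R,3R,2′S,3′S) isomer F4 and the (2S,3S,2′S,3′S) isomer F5. They are diastereomers because the axis is fixed and are separated by chromatography. F4 and F5 are re-oxidised with Dess–Martin periodinane to 14, equilibrated at C2 with DBU and recycled.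

Step 2. Discrimination between the interconverting twisted forms of the mono-lactone may be insufficient, or the poorly soluble dilactone may be reduced mainly outside the chiral complex. The fallback sets out from 2 and comes back at 5. LiAlH4 reduces 2 to racemic 4 and the conditions of step 3 give racemic 5. DCC/DMAP esterification with (S)-2-methoxy-2-phenylacetic acid gives two atropo-diastereomeric bis-esters; the R-axis isomer, the bis[(S)-2-methoxy-2-phenylacetate] F6, is isolated by crystallisation or chromatography. K2CO3/MeOH then releases enantiopure 5.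

**Further compounds**

F1 | step 8 | (R)-4,4′,5,5′,6,6′-hexakis(benzyloxy)biphenyl-2,2′-dicarbaldehyde | O=Cc1cc(OCc2ccccc2)c(OCc2ccccc2)c(OCc2ccccc2)c1-c1c(C=O)cc(OCc2ccccc2)c(OCc2ccccc2)c1OCc1ccccc1

F2 | step 8 | (R)-4,4′,5,5′,6,6′-hexakis(benzyloxy)-2,2′-bis[(E)-2-nitroethenyl]biphenyl | [O-][N+](=O)/C=C/c1cc(OCc2ccccc2)c(OCc2ccccc2)c(OCc2ccccc2)c1-c1c(/C=C/[N+](=O)[O-])cc(OCc2ccccc2)c(OCc2ccccc2)c1OCc1ccccc1

F3 | step 8 | (R-axis) 2,2′-[4,4′,5,5′,6,6′-hexakis(benzyloxy)biphenyl-2,2′-diyl]bis{3-nitro-5,7-bis[(triisopropylsilyl)oxy]-2H-chromene}, C2 epimer mixture | [O-][N+](=O)C1=Cc2c(O[Si](C(C)C)(C(C)C)C(C)C)cc(O[Si](C(C)C)(C(C)C)C(C)C)cc2OC1c1cc(OCc2ccccc2)c(OCc2ccccc2)c(OCc2ccccc2)c1-c1c(C2Oc3cc(O[Si](C(C)C)(C(C)C)C(C)C)cc(O[Si](C(C)C)(C(C)C)C(C)C)c3C=C2[N+](=O)[O-])cc(OCc2ccccc2)c(OCc2ccccc2)c1OCc1ccccc1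

F4 | step 10 | (R-axis) (2R,3R,2′S,3′S) cis,cis diastereomer of 15 | O[C@@H]1Cc2c(O[Si](C(C)C)(C(C)C)C(C)C)cc(O[Si](C(C)C)(C(C)C)C(C)C)cc2O[C@@H]1c1cc(OCc2ccccc2)c(OCc2ccccc2)c(OCc2ccccc2)c1-c1c([C@@H]2Oc3cc(O[Si](C(C)C)(C(C)C)C(C)C)cc(O[Si](C(C)C)(C(C)C)C(C)C)c3C[C@@H]2O)cc(OCc2ccccc2)c(OCc2ccccc2)c1OCc1ccccc1

F5 | step 10 | (R-axis) (2S,3S,2′S,3′S) cis,cis diastereomer of 15 | O[C@H]1Cc2c(O[Si](C(C)C)(C(C)C)C(C)C)cc(O[Si](C(C)C)(C(C)C)C(C)C)cc2O[C@H]1c1cc(OCc2ccccc2)c(OCc2ccccc2)c(OCc2ccccc2)c1-c1c([C@@H]2Oc3cc(O[Si](C(C)C)(C(C)C)C(C)C)cc(O[Si](C(C)C)(C(C)C)C(C)C)c3C[C@@H]2O)cc(OCc2ccccc2)c(OCc2ccccc2)c1OCc1ccccc1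

F6 | step 2 | (R-axis) [4,4′,5,5′,6,6′-hexakis(benzyloxy)biphenyl-2,2′-diyl]bis(methylene) bis[(S)-2-methoxy-2-phenylacetate] | CO[C@@H](c1ccccc1)C(=O)OCc1cc(OCc2ccccc2)c(OCc2ccccc2)c(OCc2ccccc2)c1-c1c(COC(=O)[C@@H](OC)c2ccccc2)cc(OCc2ccccc2)c(OCc2ccccc2)c1OCc1ccccc1
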